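Ring A hides a resorcinol: the oxygens on C3 and C5 are meta, C1 carries the ethylene bridge to ring B, and the benzylic carbon on C2 can begin as an ester carbon. The route therefore rests on cutting the C1–C2 bond of ring A, which unfolds the ring into a linear 3,5,7-triketo ester. In one operation, heating a diketo-dioxinone with methanol frees that chain, which closes by aldol condensation and aromatises to the pentasubstituted resorcylate. The precursor is a 2,2-dimethyl-1,3-dioxin-4-one whose side chain is a 1,3-diketone with the C6 4-(benzyloxy)benzyl group on its central carbon and the benzyl-protected ring B ethyl arm at its end.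

Key step: step 7

Remark: the target has no stereocentre; ring A is numbered C1 (ethylene bridge), C2 and C6 (4-hydroxybenzyl), C3 (OH), C4 (H), C5 (OMe); methyl 3-(2-hydroxyphenyl)propanoate (the methanolysis product of 3,4-dihydrocoumarin), 3-[4-(benzyloxy)phenyl]propanoic acid (O-benzyl phloretic acid) and 4-(benzyloxy)phenylmagnesium bromide in THF are taken as purchased.

Step 1
Reactants: 1 methyl 3-(2-hydroxyphenyl)propanoate
Product: 2 methyl 3-[2-(benzyloxy)phenyl]propanoate
Conditions: BnBr, K2CO3, DMF, 25 °C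
Reagents that add atoms: benzyl bromide, BrCc1ccccc1
Why: Williamson etherification; the phenoxide formed by K2CO3 is the only nucleophile present and should be benzylated faster than it can relactonise onto the methyl ester.

Step 2
Reactants: 2 methyl 3-[2-(benzyloxy)phenyl]propanoate
Product: 3 methyl 3-[2-(benzyloxy)-5-bromophenyl]propanoate
Conditions: NBS, MeCN, 25 °C, dark
Reagents that add atoms: N-bromosuccinimide, O=C1CCC(=O)N1Br
Why: electrophilic aromatic bromination; NBS in MeCN brominates alkyl aryl ethers para to oxygen, and C5 is para to the benzyloxy group and unhindered, while the unactivated O-benzyl phenyl ring and the ester should stay untouched.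

Step 3
Reactants: 3 methyl 3-[2-(benzyloxy)-5-bromophenyl]propanoate; 4 4-(benzyloxy)benzyl chloride
Product: 6 methyl 3-[2-(benzyloxy)-5-[4-(benzyloxy)benzyl]phenyl]propanoate, via benzylzinc chloride 5 (not isolated)
Conditions: 4, Zn dust, LiCl, THF, 25 °C; then 3, Pd(OAc)2 (2 mol %), SPhos (2-dicyclohexylphosphino-2',6'-dimethoxybiphenyl, 4 mol %), THF, 25 to 50 °C
Reagents that add atoms: none
Why: Negishi cross-coupling; LiCl-assisted zinc insertion into the benzylic C–Cl bond gives an organozinc that tolerates the ester, and the palladium/biarylphosphine catalyst should join it to the aryl bromide to form the diarylmethane of ring B.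

Step 4
Reactants: 6 methyl 3-[2-(benzyloxy)-5-[4-(benzyloxy)benzyl]phenyl]propanoate
Product: 7 3-[2-(benzyloxy)-5-[4-(benzyloxy)benzyl]phenyl]-N-methoxy-N-methylpropanamide
Conditions: MeNH(OMe)·HCl, iPrMgCl, THF, −20 to 0 °C; 1 M HCl
Reagents that add atoms: N,O-dimethylhydroxylamine hydrochloride, CNOC.Cl
Why: Weinreb amide formation by aminolysis of the methyl ester with the chloromagnesium amide of N,O-dimethylhydroxylamine; this gives an isolable, aprotic acyl donor whose chelated tetrahedral adduct should hold back the acidic triketone until the quench of step 6.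

Step 5
Reactants: 8 2,2,6-trimethyl-4H-1,3-dioxin-4-one; 9 3-[4-(benzyloxy)phenyl]propanoic acid
Product: 11 keto-dioxinone 6-[4-[4-(benzyloxy)phenyl]-2-oxobutyl]-2,2-dimethyl-4H-1,3-dioxin-4-one, via acyl imidazolide 10 (not isolated)
Conditions: 9, 1,1'-carbonyldiimidazole, THF, 25 °C; added to 8 (3.3 equiv) and LiN(SiMe3)2 (3.3 equiv), THF, −78 °C; 1 M HCl
Reagents that add atoms: none
Why: Claisen-type acylation of a vinylogous ester enolate; LiN(SiMe3)2 deprotonates the C6 methyl group of the dioxinone and the dienolate should attack the acyl imidazolide through that carbon, the excess dienolate taking up the imidazole N–H and the acidic proton of the product.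

Step 6
Reactants: 11 keto-dioxinone 6-[4-[4-(benzyloxy)phenyl]-2-oxobutyl]-2,2-dimethyl-4H-1,3-dioxin-4-one; 7 3-[2-(benzyloxy)-5-[4-(benzyloxy)benzyl]phenyl]-N-methoxy-N-methylpropanamide
Product: 12 diketo-dioxinone 6-[3-[4-(benzyloxy)benzyl]-6-[2-(benzyloxy)-5-[4-(benzyloxy)benzyl]phenyl]-2,4-dioxohexyl]-2,2-dimethyl-4H-1,3-dioxin-4-one (racemic at the carbon between the ketones)
Conditions: 11 (1.3 equiv), LiN(iPr)2 (2.7 equiv), THF, −78 °C; then 7, −78 to −20 °C; 1 M HCl
Reagents that add atoms: none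
Why: Claisen acylation of a 1,3-dicarbonyl dianion (Huckin–Weiler type); the second-formed, more basic carbanion at the ketone α-carbon remote from the dioxinone should attack the Weinreb amide, and the new stereocentre between the two ketones arises racemic and enolisable, which does not matter because it becomes aromatic C6.

Step 7
Reactants: 12 diketo-dioxinone 6-[3-[4-(benzyloxy)benzyl]-6-[2-(benzyloxy)-5-[4-(benzyloxy)benzyl]phenyl]-2,4-dioxohexyl]-2,2-dimethyl-4H-1,3-dioxin-4-one
Product: 15 methyl 5-[4-(benzyloxy)benzyl]-6-[2-[2-(benzyloxy)-5-[4-(benzyloxy)benzyl]phenyl]ethyl]-2,4-dihydroxybenzoate, via acylketene 13 (not isolated), via triketo ester 14 (not isolated)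
Conditions: MeOH (20 equiv), PhMe, 110 °C, sealed tube; then Cs2CO3, MeOH, 25 °C; then HCl in MeOH, 25 °C
Reagents that add atoms: methanol, CO
Why: On heating, the dioxinone should undergo retro-hetero-Diels–Alder cleavage to acetone and acylketene 13, and the large excess of methanol should add to the ketene faster than the neighbouring enol oxygen can (that path would end in a 4-hydroxypyran-2-one), giving triketo ester 14 (chain numbered from the ester carbon as C1). With Cs2CO3 the C2 methylene, lying between the ester and the C3 ketone, should add to the C7 ketone that bears the ring B arm in a 6-(enolexo)-exo-trig aldol closure, which creates the C1–C2 bond of ring A, and methanolic HCl should complete the two dehydration and enolisation events that make the ring aromatic. The closest known reaction type is the thermolysis, alcohol capture and aldol aromatisation of diketo-dioxinones to β-resorcylates. No stereocentre is formed, and the racemic carbon between the two ketones of 12 becomes the planar benzyl-bearing C6. The step needs aldol closure from C2 onto C7 rather than Claisen closure onto the ester or closure of the C8 methylene onto the C3 ketone: C2 is far more acidic than C8, the aldol additions are reversible, and a Claisen ring through the benzylated carbon would contain a quaternary centre and could not aromatise.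

Step 8
Reactants: 15 methyl 5-[4-(benzyloxy)benzyl]-6-[2-[2-(benzyloxy)-5-[4-(benzyloxy)benzyl]phenyl]ethyl]-2,4-dihydroxybenzoate
Product: 16 methyl 5-[4-(benzyloxy)benzyl]-6-[2-[2-(benzyloxy)-5-[4-(benzyloxy)benzyl]phenyl]ethyl]-2-hydroxy-4-methoxybenzoate
Conditions: MeI (1.1 equiv), K2CO3, acetone, 25 °C
Reagents that add atoms: iodomethane, CI
Why: Williamson etherification; the hydroxyl para to the ester (C5 of ring A) is the more acidic and is not hydrogen-bonded, whereas the C3 hydroxyl is tied to the ester carbonyl and should stay unalkylated under these mild conditions.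

Step 9
Reactants: 16 methyl 5-[4-(benzyloxy)benzyl]-6-[2-[2-(benzyloxy)-5-[4-(benzyloxy)benzyl]phenyl]ethyl]-2-hydroxy-4-methoxybenzoate
Product: 17 methyl 2-(benzyloxy)-5-[4-(benzyloxy)benzyl]-6-[2-[2-(benzyloxy)-5-[4-(benzyloxy)benzyl]phenyl]ethyl]-4-methoxybenzoate
Conditions: BnBr, K2CO3, DMF, 60 °C
Reagents that add atoms: benzyl bromide, BrCc1ccccc1
Why: Williamson etherification under more forcing conditions should break the hydrogen bond and cap the C3 phenol, which removes the acidic proton and the o-quinone methide pathway from the hydride and Grignard steps that follow.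

Step 10
Reactants: 17 methyl 2-(benzyloxy)-5-[4-(benzyloxy)benzyl]-6-[2-[2-(benzyloxy)-5-[4-(benzyloxy)benzyl]phenyl]ethyl]-4-methoxybenzoate
Product: 18 [2-(benzyloxy)-5-[4-(benzyloxy)benzyl]-6-[2-[2-(benzyloxy)-5-[4-(benzyloxy)benzyl]phenyl]ethyl]-4-methoxyphenyl]methanol
Conditions: LiAlH4, THF, 0 to 25 °C; H2O quench
Reagents that add atoms: none
Why: hydride reduction of the ester to the primary benzylic alcohol; LiAlH4 is small enough to reach the di-ortho-substituted ester, and aryl benzyl ethers are inert to it.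

Step 11
Reactants: 18 [2-(benzyloxy)-5-[4-(benzyloxy)benzyl]-6-[2-[2-(benzyloxy)-5-[4-(benzyloxy)benzyl]phenyl]ethyl]-4-methoxyphenyl]methanol
Product: 19 2-(benzyloxy)-5-[4-(benzyloxy)benzyl]-6-[2-[2-(benzyloxy)-5-[4-(benzyloxy)benzyl]phenyl]ethyl]-4-methoxybenzaldehyde
Conditions: activated MnO2 (excess), CH2Cl2, 25 °C
Reagents that add atoms: none
Why: MnO2 oxidation is selective for benzylic alcohols and stops at the aldehyde, and the substrate holds no other oxidisable group.

Step 12
Reactants: 19 2-(benzyloxy)-5-[4-(benzyloxy)benzyl]-6-[2-[2-(benzyloxy)-5-[4-(benzyloxy)benzyl]phenyl]ethyl]-4-methoxybenzaldehyde; 20 4-(benzyloxy)phenylmagnesium bromide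
Product: 21 [4-(benzyloxy)phenyl][2-(benzyloxy)-5-[4-(benzyloxy)benzyl]-6-[2-[2-(benzyloxy)-5-[4-(benzyloxy)benzyl]phenyl]ethyl]-4-methoxyphenyl]methanol (racemic)
Conditions: 20 (1.5 equiv), THF, 0 to 25 °C; aq. NH4Cl
Reagents that add atoms: none
Why: Grignard addition to the aldehyde installs the last aryl ring on the former ester carbon; the new carbinol stereocentre forms without control as a racemate, which is acceptable because step 13 removes it.

Step 13
Reactants: 21 [4-(benzyloxy)phenyl][2-(benzyloxy)-5-[4-(benzyloxy)benzyl]-6-[2-[2-(benzyloxy)-5-[4-(benzyloxy)benzyl]phenyl]ethyl]-4-methoxyphenyl]methanol (racemic)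
Product: 22 2,4-bis(4-hydroxybenzyl)-3-[2-[2-hydroxy-5-(4-hydroxybenzyl)phenyl]ethyl]-5-methoxyphenol (CNP0134121.0)
Conditions: H2 (1 atm), 10% Pd/C, EtOAc/MeOH, AcOH (5 vol %), 25 °C
Reagents that add atoms: none
Why: catalytic hydrogenolysis should cleave the five aryl benzyl ethers and the doubly benzylic C–OH bond, the latter helped by the ortho- and para-oxygenated rings, while the diarylmethane C–C bonds, the methyl ether and the arenes are not reduced at this pressure.

Compound list
1 | methyl 3-(2-hydroxyphenyl)propanoate | COC(=O)CCc1ccccc1O | starting material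
2 | methyl 3-[2-(benzyloxy)phenyl]propanoate | COC(=O)CCc1ccccc1OCc1ccccc1 | intermediate
3 | methyl 3-[2-(benzyloxy)-5-bromophenyl]propanoate | COC(=O)CCc1cc(Br)ccc1OCc1ccccc1 | intermediate
4 | 4-(benzyloxy)benzyl chloride | ClCc1ccc(OCc2ccccc2)cc1 | starting material
5 | [4-(benzyloxy)benzyl]zinc chloride (not isolated) | Cl[Zn]Cc1ccc(OCc2ccccc2)cc1 | intermediate
6 | methyl 3-[2-(benzyloxy)-5-[4-(benzyloxy)benzyl]phenyl]propanoate | COC(=O)CCc1cc(Cc2ccc(OCc3ccccc3)cc2)ccc1OCc1ccccc1 | intermediate
7 | 3-[2-(benzyloxy)-5-[4-(benzyloxy)benzyl]phenyl]-N-methoxy-N-methylpropanamide | CON(C)C(=O)CCc1cc(Cc2ccc(OCc3ccccc3)cc2)ccc1OCc1ccccc1 | intermediate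
8 | 2,2,6-trimethyl-4H-1,3-dioxin-4-one | CC1=CC(=O)OC(C)(C)O1 | starting material
9 | 3-[4-(benzyloxy)phenyl]propanoic acid | OC(=O)CCc1ccc(OCc2ccccc2)cc1 | starting material
10 | 1-[3-[4-(benzyloxy)phenyl]propanoyl]imidazole (not isolated) | O=C(CCc1ccc(OCc2ccccc2)cc1)n1ccnc1 | intermediate
11 | 6-[4-[4-(benzyloxy)phenyl]-2-oxobutyl]-2,2-dimethyl-4H-1,3-dioxin-4-one | CC1(C)OC(CC(=O)CCc2ccc(OCc3ccccc3)cc2)=CC(=O)O1 | intermediate
12 | 6-[3-[4-(benzyloxy)benzyl]-6-[2-(benzyloxy)-5-[4-(benzyloxy)benzyl]phenyl]-2,4-dioxohexyl]-2,2-dimethyl-4H-1,3-dioxin-4-one (racemic, enolisable centre) | CC1(C)OC(CC(=O)C(Cc2ccc(OCc3ccccc3)cc2)C(=O)CCc2cc(Cc3ccc(OCc4ccccc4)cc3)ccc2OCc2ccccc2)=CC(=O)O1 | intermediate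
13 | 6-[4-(benzyloxy)benzyl]-9-[2-(benzyloxy)-5-[4-(benzyloxy)benzyl]phenyl]-3,5,7-trioxonon-1-en-1-one (acylketene, racemic, not isolated) | O=C=CC(=O)CC(=O)C(Cc1ccc(OCc2ccccc2)cc1)C(=O)CCc1cc(Cc2ccc(OCc3ccccc3)cc2)ccc1OCc1ccccc1 | intermediate
14 | methyl 6-[4-(benzyloxy)benzyl]-9-[2-(benzyloxy)-5-[4-(benzyloxy)benzyl]phenyl]-3,5,7-trioxononanoate (racemic, not isolated) | COC(=O)CC(=O)CC(=O)C(Cc1ccc(OCc2ccccc2)cc1)C(=O)CCc1cc(Cc2ccc(OCc3ccccc3)cc2)ccc1OCc1ccccc1 | intermediate
15 | methyl 5-[4-(benzyloxy)benzyl]-6-[2-[2-(benzyloxy)-5-[4-(benzyloxy)benzyl]phenyl]ethyl]-2,4-dihydroxybenzoate | COC(=O)c1c(O)cc(O)c(Cc2ccc(OCc3ccccc3)cc2)c1CCc1cc(Cc2ccc(OCc3ccccc3)cc2)ccc1OCc1ccccc1 | intermediate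
16 | methyl 5-[4-(benzyloxy)benzyl]-6-[2-[2-(benzyloxy)-5-[4-(benzyloxy)benzyl]phenyl]ethyl]-2-hydroxy-4-methoxybenzoate | COC(=O)c1c(O)cc(OC)c(Cc2ccc(OCc3ccccc3)cc2)c1CCc1cc(Cc2ccc(OCc3ccccc3)cc2)ccc1OCc1ccccc1 | intermediate
17 | methyl 2-(benzyloxy)-5-[4-(benzyloxy)benzyl]-6-[2-[2-(benzyloxy)-5-[4-(benzyloxy)benzyl]phenyl]ethyl]-4-methoxybenzoate | COC(=O)c1c(OCc2ccccc2)cc(OC)c(Cc2ccc(OCc3ccccc3)cc2)c1CCc1cc(Cc2ccc(OCc3ccccc3)cc2)ccc1OCc1ccccc1 | intermediate
18 | [2-(benzyloxy)-5-[4-(benzyloxy)benzyl]-6-[2-[2-(benzyloxy)-5-[4-(benzyloxy)benzyl]phenyl]ethyl]-4-methoxyphenyl]methanol | OCc1c(OCc2ccccc2)cc(OC)c(Cc2ccc(OCc3ccccc3)cc2)c1CCc1cc(Cc2ccc(OCc3ccccc3)cc2)ccc1OCc1ccccc1 | intermediate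
19 | 2-(benzyloxy)-5-[4-(benzyloxy)benzyl]-6-[2-[2-(benzyloxy)-5-[4-(benzyloxy)benzyl]phenyl]ethyl]-4-methoxybenzaldehyde | O=Cc1c(OCc2ccccc2)cc(OC)c(Cc2ccc(OCc3ccccc3)cc2)c1CCc1cc(Cc2ccc(OCc3ccccc3)cc2)ccc1OCc1ccccc1 | intermediate
20 | 4-(benzyloxy)phenylmagnesium bromide (solution in THF) | Br[Mg]c1ccc(OCc2ccccc2)cc1 | starting material
21 | [4-(benzyloxy)phenyl][2-(benzyloxy)-5-[4-(benzyloxy)benzyl]-6-[2-[2-(benzyloxy)-5-[4-(benzyloxy)benzyl]phenyl]ethyl]-4-methoxyphenyl]methanol (racemic) | OC(c1ccc(OCc2ccccc2)cc1)c1c(OCc2ccccc2)cc(OC)c(Cc2ccc(OCc3ccccc3)cc2)c1CCc1cc(Cc2ccc(OCc3ccccc3)cc2)ccc1OCc1ccccc1 | intermediate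
22 | 2,4-bis(4-hydroxybenzyl)-3-[2-[2-hydroxy-5-(4-hydroxybenzyl)phenyl]ethyl]-5-methoxyphenol (CNP0134121.0, achiral) | COc1cc(O)c(Cc2ccc(O)cc2)c(CCc2cc(Cc3ccc(O)cc3)ccc2O)c1Cc1ccc(O)cc1 | target

Total step count: 13. Longest linear sequence: 12 steps (steps 1 to 4, then 6 to 13); the other branch is step 5 followed by steps 6 to 13.

Steps most likely to fail

Step 7. The acylketene may be captured by the internal enol oxygen before methanol reaches it (pyranone formation), the chain may close from the wrong end, or the cyclic aldol may stall before dehydration. The fallback reverses the order of events so that the ring is aromatic before any ketene exists. Setting out from 12, treatment with Et3N in CH2Cl2 at 25 °C should condense the dioxinone-bound carbon with the ketone that bears the ring B arm while the heterocycle stays closed, giving 7-hydroxy-6-[4-(benzyloxy)benzyl]-5-[2-[2-(benzyloxy)-5-[4-(benzyloxy)benzyl]phenyl]ethyl]-2,2-dimethyl-4H-1,3-benzodioxin-4-one F1. NaOMe in MeOH at 50 °C should then open the aryl acetonide by transesterification with loss of acetone, and the route is rejoined at 15.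

Step 6. Acyl transfer to the substituted carbanion may be slow, and proton transfer or O-acylation may consume the dianion. The fallback replaces acyl transfer by aldol addition followed by oxidation. Setting out from 7, reduction with iBu2AlH in THF at −78 °C should give 3-[2-(benzyloxy)-5-[4-(benzyloxy)benzyl]phenyl]propanal F2. The dianion of 11 (LiN(iPr)2, THF, −78 °C) should add to this aldehyde quickly and irreversibly to give 6-[3-[4-(benzyloxy)benzyl]-6-[2-(benzyloxy)-5-[4-(benzyloxy)benzyl]phenyl]-4-hydroxy-2-oxohexyl]-2,2-dimethyl-4H-1,3-dioxin-4-one F3 as a diastereomer mixture, both of whose stereocentres are erased later. Oxidation with Dess–Martin periodinane in CH2Cl2 returns the route at 12.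

Step 3. Zinc insertion into the electron-rich benzylic chloride may be accompanied by Wurtz-type homocoupling, and oxidative addition of the electron-rich aryl bromide may be slow. The fallback exchanges the roles of the partners in a Suzuki–Miyaura coupling. Setting out from 3, borylation with bis(pinacolato)diboron, PdCl2(dppf) and KOAc in dioxane at 90 °C should give methyl 3-[2-(benzyloxy)-5-(4,4,5,5-tetramethyl-1,3,2-dioxaborolan-2-yl)phenyl]propanoate F4. Coupling of this boronate with benzylic chloride 4 (Pd(PPh3)4, K2CO3, DME/H2O, 80 °C) rejoins the route at 6.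

Further compounds
F1 | step 7 | 7-hydroxy-6-[4-(benzyloxy)benzyl]-5-[2-[2-(benzyloxy)-5-[4-(benzyloxy)benzyl]phenyl]ethyl]-2,2-dimethyl-4H-1,3-benzodioxin-4-one | CC1(C)OC(=O)c2c(O1)cc(O)c(Cc3ccc(OCc4ccccc4)cc3)c2CCc2cc(Cc3ccc(OCc4ccccc4)cc3)ccc2OCc2ccccc2
F2 | step 6 | 3-[2-(benzyloxy)-5-[4-(benzyloxy)benzyl]phenyl]propanal | O=CCCc1cc(Cc2ccc(OCc3ccccc3)cc2)ccc1OCc1ccccc1
F3 | step 6 | 6-[3-[4-(benzyloxy)benzyl]-6-[2-(benzyloxy)-5-[4-(benzyloxy)benzyl]phenyl]-4-hydroxy-2-oxohexyl]-2,2-dimethyl-4H-1,3-dioxin-4-one (mixture of diastereomers) | CC1(C)OC(CC(=O)C(Cc2ccc(OCc3ccccc3)cc2)C(O)CCc2cc(Cc3ccc(OCc4ccccc4)cc3)ccc2OCc2ccccc2)=CC(=O)O1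
F4 | step 3 | methyl 3-[2-(benzyloxy)-5-(4,4,5,5-tetramethyl-1,3,2-dioxaborolan-2-yl)phenyl]propanoate | COC(=O)CCc1cc(B2OC(C)(C)C(C)(C)O2)ccc1OCc1ccccc1
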